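Catalyst is conserved in a closed flask: each unit charged stays there in some form, whether or not that form works. I hold that count against two earlier runs, which differ in loading but carry the same impurity.

| flask | left-handed substrate | right-handed substrate | partner | free catalyst | impurity | remark | time |
|---|---|---|---|---|---|---|---|
| dusk | 0.80 M | 0.80 M | 2 equiv | 0.25 mol% | 2.9 mM | run made earlier |  |
| midnight | 0.80 M | 0.80 M | 2 equiv | 1 mol% | 2.9 mM | run made earlier |  |
| flask | 0.80 M | 0.80 M | 2.00 equiv | 0.5 mol% | 2.9 mM |  | 2.0 h |

| run | time / min | left-handed substrate / % | right-handed substrate / % | left-handed product / % |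
|---|---|---|---|---|
| dusk | 5.00 | 48.3 | 49.4 | 1.6 |
| dusk | 15.0 | 49.3 | 51.1 | 0 |
| dusk | 25.0 | 48.6 | 51.3 | 0 |
| dusk | 40.0 | 49.7 | 48.4 | 1.3 |
| dusk | 60.0 | 50.6 | 49.6 | 0.2 |
| dusk | 80.0 | 50.8 | 51.1 | 0.4 |
| midnight | 6.00 | 45.0 | 50.0 | 4.6 |
| midnight | 10.0 | 39.4 | 50.1 | 11.0 |
| midnight | 15.0 | 33.4 | 50.6 | 16.0 |
| midnight | 25.0 | 28.3 | 48.8 | 18.2 |
| midnight | 40.0 | 24.0 | 46.3 | 27.1 |
| midnight | 80.0 | 11.1 | 47.3 | 37.7 |

(each reading ± 1 percentage point)

- free catalyst is single-handed; left-handed substrate and right-handed substrate are mirror images of each other, charged as a racemate, each of them at the stated concentration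
- an excess is the difference of the two amounts in percent of their sum
- an excess is below zero if the other one leads

- part of the left-handed substrate and right-handed substrate charged together that has reacted at 2.0 h
- excess of left-handed product over right-handed product in the product at 2.0 h
- excess of right-handed substrate over left-handed substrate among what is left of the two at 2.0 h

The dusk run has 2.00 mM of catalyst against 2.9 mM of impurity, and its left-handed product reads 0.4% at 80.0 min, within the scatter of nothing. The midnight run has 8.00 mM of catalyst and turns over. So I take the impurity to remove catalyst one for one. In the flask, 4.00 mM charged less 2.9 mM gives 1.10 mM. This working margin, catalyst charged less impurity charged, is −0.900 mM at dusk and 5.10 mM at midnight.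

Now I run the flask slowly. In the first instants the impurity meets the catalyst, and I expect 27.5% of the charge to survive. Through the middle the partner is charged at 2.00 equiv, so I neglect its fall and treat the left-handed substrate as decaying pseudo-first-order, at a rate I take as proportional to the margin. On that clock, 2.0 h here equals 25.9 min at midnight. At the end I therefore read the midnight run at 25.0 min: left-handed substrate 28.3%, right-handed substrate 48.8%. I commit to 22.9% reacted and a substrate excess of 26.6%, with the product mostly left-handed.

The forecast gives c 21% (17% to 26%), eP 89% (78% to 96%) and eS 24% (18% to 30%), holding that “the impurity kills catalyst about 1:1”.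

The flask gives c 29.2%, eP 86.2% and eS 37.7%, so more has reacted than my 22.9%.

    partner + free catalyst + left-handed substrate → free catalyst + left-handed product (k = 6.74 L² mol⁻² min⁻¹)
    partner + free catalyst + right-handed substrate → free catalyst + right-handed product (k = 0.215 L² mol⁻² min⁻¹)
    left-handed product ⇌ right-handed product (k = 3.87 × 10⁻⁴ min⁻¹)
    2 free catalyst ⇌ resting dimer, settled at all times (K = 304 L mol⁻¹)
    free catalyst + impurity → spent catalyst (k = 755 L mol⁻¹ min⁻¹)

In this flask the impurity reads 0.0388% at 0.200 h; at 2.00 h free catalyst 18.9% and resting dimer 8.65% make 27.6% of the charge, matching the margin's 27.5%, beside spent catalyst 72.5%. The left-handed substrate uses partner 31 times as fast as the right-handed just after the start, and 14 times as fast at 2.00 h. The neighbour flask, with 0.012 M of impurity, has a margin of −8.00 mM, which predicts 66.7% of its impurity left; it holds 67%, with spent catalyst at 100% and 0.298% reacted.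

The earlier runs and the new flask come from a simulation for an exercise, and the scatter is random.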